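**Retrosynthetic overview**

1. Target 29 ⇐ acetonide 28 (deprotected last) ⇐ E-selective cross-metathesis (C1'=C2') of homoallylic acetate 19 with vinyl lactone 27.
2. 19 ⇐ syn-diol 16 (acetonide on, PMB off, acetate on) ⇐ 1,3-syn reduction of β-hydroxy ketone 14.
3. Key C–C bond (C7'–C8'): intermolecular boron aldol of methyl ketone 10 with 3-phenylpropanal 11; the C4' OPMB group controls C8' (1,5-anti).
4. 10 ⇐ (R)-epichlorohydrin (vinyl Grignard, then dithiane acyl anion). 27 ⇐ (S)-epichlorohydrin (vinyl Grignard, ylide homologation, acrylate, RCM).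
5. Rings: the dihydropyranone, the only ring of the target, is closed first on the small fragment (step 14). The 1,3-dioxane is a temporary protecting ring (made in step 8, opened in step 16).

Assumption: locants are C2–C6 for the lactone ring and C1'–C10' for the side chain counted from the ring; commercial (R)- and (S)-epichlorohydrin of at least 98% ee supply C4' and C6.

The target is (6S) on the ring and (4'R,6'R,8'R) on the chain: C4'/C6' anti, C6'/C8' syn, C4'/C8' 1,5-anti.

**Route**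

Step 1
Reactants: 1 (R)-epichlorohydrin; 2 vinylmagnesium bromide
Product: 3 (2R)-1-chloropent-4-en-2-ol
Conditions: CuI (10 mol%), THF, −40 → −20 °C; aq. NH4Cl
Reagents that add atoms: none
Why: Copper-catalysed Grignard opening of the epoxide (SN2 at the unsubstituted CH2) does not touch the stereocentre, so the chlorohydrin keeps the configuration of 1.

Step 2
Reactants: 3
Product: 4 (2R)-2-(prop-2-en-1-yl)oxirane
Conditions: powdered NaOH, Et2O, 0 °C → rt; distil (bp about 85 °C)
Reagents that add atoms: none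
Why: Intramolecular Williamson etherification (alkoxide displaces the primary chloride) closes the epoxide without involving the stereocentre.

Step 3
Reactants: 4; 5 2-methyl-1,3-dithiane
Product: 7 (2R)-1-(2-methyl-1,3-dithian-2-yl)pent-4-en-2-ol, via 2-lithio-2-methyl-1,3-dithiane 6 (not isolated)
Conditions: 5, n-BuLi, THF, −30 °C, 2 h; then 4, −30 → 0 °C; aq. NH4Cl
Reagents that add atoms: none
Why: Corey–Seebach acyl-anion (umpolung) opening of the terminal epoxide at its CH2 gives the masked β-hydroxy methyl ketone with the carbinol centre unchanged.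

Step 4
Reactants: 7
Product: 9 2-[(2R)-2-[(4-methoxybenzyl)oxy]pent-4-en-1-yl]-2-methyl-1,3-dithiane, via sodium alkoxide 8 (not isolated)
Conditions: NaH, THF/DMF, 0 °C; then PMBCl, Bu4NI (cat.), 0 °C → rt
Reagents that add atoms: 4-methoxybenzyl chloride (PMBCl), COc1ccc(CCl)cc1
Why: Williamson etherification of an unhindered secondary alkoxide; the dithiane has no acidic C2–H, and the PMB ether is the group needed for 1,5-induction in step 6.

Step 5
Reactants: 9
Product: 10 (4R)-4-[(4-methoxybenzyl)oxy]hept-6-en-2-one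
Conditions: MeI (10 equiv), CaCO3, MeCN/H2O 9:1, 45 °C
Reagents that add atoms: water, O
Why: S-methylation-assisted dithiane hydrolysis under CaCO3 buffering unveils the methyl ketone without β-elimination of the PMB ether and without touching the alkene.

Step 6
Reactants: 10; 11 3-phenylpropanal
Product: 14 (3R,7R)-3-hydroxy-7-[(4-methoxybenzyl)oxy]-1-phenyldec-9-en-5-one, via dibutylboron enolate 12 (not isolated), via dibutylboron aldolate 13 (not isolated)
Conditions: n-Bu2BOTf (1.2 equiv), i-Pr2NEt (1.5 equiv), Et2O, −78 °C, 1 h; then 11, −78 °C, 3 h; pH 7 buffer/MeOH/30% H2O2, 0 °C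
Reagents that add atoms: none
Why: Boron-mediated methyl ketone aldol: kinetic enolisation on the methyl side, then 1,5-anti induction from the β-OPMB group sets C8' as R (expected dr about 10:1 or better; the minor isomer is removed by chromatography).

Step 7
Reactants: 14
Product: 16 (3R,5R,7R)-7-[(4-methoxybenzyl)oxy]-1-phenyldec-9-ene-3,5-diol, via diethylboron chelate 15 (not isolated)
Conditions: Et2BOMe (1.2 equiv), THF/MeOH 4:1, −78 °C; NaBH4, −78 °C, 3 h; then pH 7 buffer/MeOH/30% H2O2, 0 °C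
Reagents that add atoms: none
Why: Narasaka–Prasad reduction: external hydride attacks the six-membered boron chelate of the β-hydroxy ketone axially and gives the 1,3-syn diol, setting C6' as R.

Step 8
Reactants: 16
Product: 17 (4S,6R)-4-[(2R)-2-[(4-methoxybenzyl)oxy]pent-4-en-1-yl]-2,2-dimethyl-6-(2-phenylethyl)-1,3-dioxane
Conditions: Me2C(OMe)2, PPTS (cat.), CH2Cl2, rt
Reagents that add atoms: 2,2-dimethoxypropane, COC(C)(C)OC
Why: Acid-catalysed acetal exchange gives the chair acetonide of the syn-diol, which also confirms the syn relationship (13C methyl signals near 19 and 30 ppm).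

Step 9
Reactants: 17
Product: 18 (2R)-1-[(4S,6R)-2,2-dimethyl-6-(2-phenylethyl)-1,3-dioxan-4-yl]pent-4-en-2-ol
Conditions: DDQ (1.3 equiv), CH2Cl2/pH 7 buffer 10:1, 0 °C → rt
Reagents that add atoms: none
Why: Oxidative PMB cleavage (benzylic hydride abstraction, then hydrolysis of the oxocarbenium ion) is selective for the electron-rich benzyl ether; the buffered medium spares the acetonide and the alkene.

Step 10
Reactants: 18
Product: 19 (2R)-1-[(4R,6R)-2,2-dimethyl-6-(2-phenylethyl)-1,3-dioxan-4-yl]pent-4-en-2-yl acetate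
Conditions: Ac2O, pyridine, DMAP (cat.), CH2Cl2, 0 °C → rt
Reagents that add atoms: acetic anhydride, CC(=O)OC(C)=O
Why: DMAP-catalysed acylation of the only free hydroxyl places the acetate on C4' unambiguously (the ring descriptor changes from 4S to 4R only through CIP priorities).

Step 11
Reactants: 20 (S)-epichlorohydrin; 2 vinylmagnesium bromide
Product: 21 (2S)-1-chloropent-4-en-2-ol
Conditions: CuI (10 mol%), THF, −40 → −20 °C; aq. NH4Cl
Reagents that add atoms: none
Why: Same copper-catalysed Grignard epoxide opening as step 1, in the enantiomeric series.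

Step 12
Reactants: 21
Product: 24 (3S)-hexa-1,5-dien-3-ol, via (2S)-2-allyloxirane 22 (not isolated), via sulfonium betaine 23 (not isolated)
Conditions: Me3S+ I− (4 equiv), n-BuLi (3.8 equiv), THF, −20 °C; then 21, −20 °C → rt; aq. NH4Cl
Reagents that add atoms: trimethylsulfonium iodide, C[S+](C)C.[I-]
Why: The ylide first closes the chlorohydrin to the epoxide, then opens it at the CH2 (Corey–Chaykovsky-type attack), and the betaine ylide loses Me2S by α',β-elimination to give the one-carbon-homologated allylic alcohol with the carbinol centre unchanged.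

Step 13
Reactants: 24; 25 acryloyl chloride
Product: 26 (3S)-hexa-1,5-dien-3-yl prop-2-enoate
Conditions: Et3N, DMAP (cat.), CH2Cl2, 0 °C
Reagents that add atoms: none
Why: Simple O-acylation of the secondary alcohol at low temperature, which avoids polymerisation of the acrylate.

Step 14
Reactants: 26
Product: 27 (6S)-6-ethenyl-5,6-dihydro-2H-pyran-2-one
Conditions: first-generation Grubbs catalyst RuCl2(=CHPh)(PCy3)2 (5 mol%), Ti(OiPr)4 (0.3 equiv), CH2Cl2 (0.01 M), 40 °C
Reagents that add atoms: none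
Why: Ring-closing metathesis: the carbene loads on the unhindered homoallylic alkene and closes onto the acrylate to the six-membered lactone, in preference to the butenolide that would need the hindered allylic vinyl group, which stays free.

Step 15
Reactants: 19; 27 (2.5 equiv)
Product: 28 (2R,4E)-1-[(4R,6R)-2,2-dimethyl-6-(2-phenylethyl)-1,3-dioxan-4-yl]-5-[(2S)-6-oxo-3,6-dihydro-2H-pyran-2-yl]pent-4-en-2-yl acetate
Conditions: second-generation Grubbs catalyst RuCl2(=CHPh)(PCy3)(H2IMes) (2 × 4 mol%), CH2Cl2, 40 °C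
Reagents that add atoms: none
Why: Olefin cross-metathesis between the reactive homoallylic alkene and the slower-dimerising allylic-oxygenated vinyl group, run with excess 27, gives the thermodynamically favoured E-alkene; no stereocentre is touched.

Step 16
Reactants: 28
Product: 29 (1E,4R,6R,8R)-6,8-dihydroxy-1-[(2S)-6-oxo-3,6-dihydro-2H-pyran-2-yl]-10-phenyldec-1-en-4-yl acetate (target)
Conditions: AcOH/H2O 4:1, rt → 35 °C
Reagents that add atoms: none
Why: Mild acid-catalysed acetal hydrolysis frees the syn-diol; under weakly acidic, non-basic conditions the acetate does not migrate and the unsaturated lactone survives.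

**Compound list**

1 | (R)-epichlorohydrin | ClC[C@H]1CO1 | starting material
2 | vinylmagnesium bromide | C=C[Mg]Br | starting material
3 | (2R)-1-chloropent-4-en-2-ol | ClC[C@H](O)CC=C | intermediate
4 | (2R)-2-(prop-2-en-1-yl)oxirane | C=CC[C@@H]1CO1 | intermediate
5 | 2-methyl-1,3-dithiane | CC1SCCCS1 | starting material
6 | 2-lithio-2-methyl-1,3-dithiane | [Li]C1(C)SCCCS1 | intermediate (not isolated)
7 | (2R)-1-(2-methyl-1,3-dithian-2-yl)pent-4-en-2-ol | CC1(C[C@H](O)CC=C)SCCCS1 | intermediate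
8 | sodium (2R)-1-(2-methyl-1,3-dithian-2-yl)pent-4-en-2-olate | CC1(C[C@H]([O-])CC=C)SCCCS1.[Na+] | intermediate (not isolated)
9 | 2-[(2R)-2-[(4-methoxybenzyl)oxy]pent-4-en-1-yl]-2-methyl-1,3-dithiane | CC1(C[C@H](OCc2ccc(OC)cc2)CC=C)SCCCS1 | intermediate
10 | (4R)-4-[(4-methoxybenzyl)oxy]hept-6-en-2-one | CC(=O)C[C@H](OCc1ccc(OC)cc1)CC=C | intermediate
11 | 3-phenylpropanal | O=CCCc1ccccc1 | starting material
12 | dibutylboron enolate of 10 (O-bound at C2, terminal C1=C2 enol double bond, 4R) | C=C(OB(CCCC)CCCC)C[C@H](OCc1ccc(OC)cc1)CC=C | intermediate (not isolated)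
13 | dibutylboron aldolate, the O-BBu2 derivative of 14 (3R,7R) | CCCCB(CCCC)O[C@H](CCc1ccccc1)CC(=O)C[C@H](OCc1ccc(OC)cc1)CC=C | intermediate (not isolated)
14 | (3R,7R)-3-hydroxy-7-[(4-methoxybenzyl)oxy]-1-phenyldec-9-en-5-one | O[C@H](CCc1ccccc1)CC(=O)C[C@H](OCc1ccc(OC)cc1)CC=C | intermediate
15 | diethylboron chelate, the O-BEt2 derivative of 14 with boron coordinated to the ketone (3R,7R) | CCB(CC)O[C@H](CCc1ccccc1)CC(=O)C[C@H](OCc1ccc(OC)cc1)CC=C | intermediate (not isolated)
16 | (3R,5R,7R)-7-[(4-methoxybenzyl)oxy]-1-phenyldec-9-ene-3,5-diol | O[C@H](CCc1ccccc1)C[C@@H](O)C[C@H](OCc1ccc(OC)cc1)CC=C | intermediate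
17 | (4S,6R)-4-[(2R)-2-[(4-methoxybenzyl)oxy]pent-4-en-1-yl]-2,2-dimethyl-6-(2-phenylethyl)-1,3-dioxane | COc1ccc(CO[C@H](CC=C)C[C@H]2C[C@@H](CCc3ccccc3)OC(C)(C)O2)cc1 | intermediate
18 | (2R)-1-[(4S,6R)-2,2-dimethyl-6-(2-phenylethyl)-1,3-dioxan-4-yl]pent-4-en-2-ol | O[C@H](CC=C)C[C@H]1C[C@@H](CCc2ccccc2)OC(C)(C)O1 | intermediate
19 | (2R)-1-[(4R,6R)-2,2-dimethyl-6-(2-phenylethyl)-1,3-dioxan-4-yl]pent-4-en-2-yl acetate | CC(=O)O[C@H](CC=C)C[C@H]1C[C@@H](CCc2ccccc2)OC(C)(C)O1 | intermediate
20 | (S)-epichlorohydrin | ClC[C@@H]1CO1 | starting material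
21 | (2S)-1-chloropent-4-en-2-ol | ClC[C@@H](O)CC=C | intermediate
22 | (2S)-2-(prop-2-en-1-yl)oxirane [(2S)-2-allyloxirane] | C=CC[C@H]1CO1 | intermediate (not isolated)
23 | dimethyl[(3S)-3-oxidohex-5-en-1-yl]sulfonium (sulfonium betaine) | C[S+](C)CC[C@@H]([O-])CC=C | intermediate (not isolated)
24 | (3S)-hexa-1,5-dien-3-ol | C=C[C@@H](O)CC=C | intermediate
25 | acryloyl chloride | C=CC(=O)Cl | starting material
26 | (3S)-hexa-1,5-dien-3-yl prop-2-enoate | C=CC(=O)O[C@H](C=C)CC=C | intermediate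
27 | (6S)-6-ethenyl-5,6-dihydro-2H-pyran-2-one | C=C[C@@H]1CC=CC(=O)O1 | intermediate
28 | (2R,4E)-1-[(4R,6R)-2,2-dimethyl-6-(2-phenylethyl)-1,3-dioxan-4-yl]-5-[(2S)-6-oxo-3,6-dihydro-2H-pyran-2-yl]pent-4-en-2-yl acetate | CC(=O)O[C@H](C/C=C/[C@@H]1CC=CC(=O)O1)C[C@H]2C[C@@H](CCc3ccccc3)OC(C)(C)O2 | intermediate
29 | (1E,4R,6R,8R)-6,8-dihydroxy-1-[(2S)-6-oxo-3,6-dihydro-2H-pyran-2-yl]-10-phenyldec-1-en-4-yl acetate | CC(=O)O[C@H](C/C=C/[C@@H]1CC=CC(=O)O1)C[C@H](O)C[C@H](O)CCc1ccccc1 | target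

**Step count and risks**

Total steps: 16. Longest linear sequence: 12 steps (steps 1–10, 15, 16); the lactone branch is steps 11–14.

Step 6 (diastereoselectivity of the 1,5-anti aldol). If the dr is unsatisfactory, C8' is taken from the chiral pool and the C7'–C8' bond is made by a dithiane–epoxide coupling instead. The fallback sets out from epoxide 4, which is opened with 2-lithio-1,3-dithiane (n-BuLi, THF, −30 °C) to (2R)-1-(1,3-dithian-2-yl)pent-4-en-2-ol F1. F1 is protected (NaH, PMBCl) as 2-[(2R)-2-[(4-methoxybenzyl)oxy]pent-4-en-1-yl]-1,3-dithiane F2. In parallel, (R)-epichlorohydrin 1 and benzylmagnesium chloride with catalytic CuI give (2R)-1-chloro-4-phenylbutan-2-ol F3, which NaOH closes to (2R)-2-(2-phenylethyl)oxirane F4. Lithiation of F2 (t-BuLi, THF/HMPA, −78 °C) and addition to F4 gives 2-[(2R)-2-hydroxy-4-phenylbutyl]-2-[(2R)-2-[(4-methoxybenzyl)oxy]pent-4-en-1-yl]-1,3-dithiane F5. MeI/CaCO3 in aqueous MeCN then unmasks the ketone, and the fallback comes back to the route at 14.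

Step 15 (cross-metathesis yield, homodimerisation of 19). If the convergent coupling is poor, the lactone is built on the chain. The fallback sets out from 19. Cross-metathesis with crotonaldehyde (second-generation Hoveyda–Grubbs catalyst RuCl2(=CH-C6H4-2-OiPr)(H2IMes), CH2Cl2, 40 °C) gives (2R,4E)-1-[(4R,6R)-2,2-dimethyl-6-(2-phenylethyl)-1,3-dioxan-4-yl]-6-oxohex-4-en-2-yl acetate F6. Brown allylation with (−)-Ipc2B(allyl), the reagent made from (+)-α-pinene (Et2O, −78 °C, ethanolamine work-up to spare the acetate), gives (2R,4E,6S)-1-[(4R,6R)-2,2-dimethyl-6-(2-phenylethyl)-1,3-dioxan-4-yl]-6-hydroxynona-4,8-dien-2-yl acetate F7. Acryloyl chloride/Et3N gives the acrylate of F7, (4S,5E,8R)-8-acetoxy-9-[(4R,6R)-2,2-dimethyl-6-(2-phenylethyl)-1,3-dioxan-4-yl]nona-1,5-dien-4-yl prop-2-enoate F8. Ring-closing metathesis with first-generation Grubbs catalyst RuCl2(=CHPh)(PCy3)2 closes the dihydropyranone, and the fallback comes back to the route at 28.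

Step 16 (acetonide removal next to a 1,3-related acetate: risk of acyl migration or incomplete hydrolysis). If acid causes trouble, the diol is carried as silyl ethers that come off with fluoride. The fallback sets out from 16, which TBSOTf/2,6-lutidine converts to the bis-TBS ether of diol 16 F9. DDQ (buffered CH2Cl2) removes the PMB group to give the C4' alcohol from F9 F10. Ac2O/pyridine/DMAP gives the C4' acetate of F10 F11. Cross-metathesis with 27 (second-generation Grubbs catalyst RuCl2(=CHPh)(PCy3)(H2IMes)) gives the bis-TBS ether of 29 F12. HF·pyridine in THF/pyridine (0 °C → rt) removes both silyl groups, and the fallback comes back to the route at 29.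

**Further compounds**

F1 | step 6 | (2R)-1-(1,3-dithian-2-yl)pent-4-en-2-ol | O[C@H](CC=C)CC1SCCCS1
F2 | step 6 | 2-[(2R)-2-[(4-methoxybenzyl)oxy]pent-4-en-1-yl]-1,3-dithiane | COc1ccc(CO[C@H](CC=C)CC2SCCCS2)cc1
F3 | step 6 | (2R)-1-chloro-4-phenylbutan-2-ol | ClC[C@H](O)CCc1ccccc1
F4 | step 6 | (2R)-2-(2-phenylethyl)oxirane | c1ccccc1CC[C@@H]1CO1
F5 | step 6 | 2-[(2R)-2-hydroxy-4-phenylbutyl]-2-[(2R)-2-[(4-methoxybenzyl)oxy]pent-4-en-1-yl]-1,3-dithiane | O[C@H](CCc1ccccc1)CC1(C[C@H](OCc2ccc(OC)cc2)CC=C)SCCCS1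
F6 | step 15 | (2R,4E)-1-[(4R,6R)-2,2-dimethyl-6-(2-phenylethyl)-1,3-dioxan-4-yl]-6-oxohex-4-en-2-yl acetate | CC(=O)O[C@H](C/C=C/C=O)C[C@H]1C[C@@H](CCc2ccccc2)OC(C)(C)O1
F7 | step 15 | (2R,4E,6S)-1-[(4R,6R)-2,2-dimethyl-6-(2-phenylethyl)-1,3-dioxan-4-yl]-6-hydroxynona-4,8-dien-2-yl acetate | CC(=O)O[C@H](C/C=C/[C@@H](O)CC=C)C[C@H]1C[C@@H](CCc2ccccc2)OC(C)(C)O1
F8 | step 15 | (4S,5E,8R)-8-acetoxy-9-[(4R,6R)-2,2-dimethyl-6-(2-phenylethyl)-1,3-dioxan-4-yl]nona-1,5-dien-4-yl prop-2-enoate | CC(=O)O[C@H](C/C=C/[C@@H](OC(=O)C=C)CC=C)C[C@H]1C[C@@H](CCc2ccccc2)OC(C)(C)O1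
F9 | step 16 | bis(tert-butyldimethylsilyl) ether of diol 16 (C6' and C8' OTBS, C4' OPMB, stereocentres as in 16) | CC(C)(C)[Si](C)(C)O[C@H](CCc1ccccc1)C[C@@H](O[Si](C)(C)C(C)(C)C)C[C@H](OCc1ccc(OC)cc1)CC=C
F10 | step 16 | C4' alcohol from F9 (PMB removed, C6' and C8' OTBS) | CC(C)(C)[Si](C)(C)O[C@H](CCc1ccccc1)C[C@@H](O[Si](C)(C)C(C)(C)C)C[C@H](O)CC=C
F11 | step 16 | C4' acetate of F10 | CC(C)(C)[Si](C)(C)O[C@H](CCc1ccccc1)C[C@@H](O[Si](C)(C)C(C)(C)C)C[C@H](OC(C)=O)CC=C
F12 | step 16 | 6',8'-bis-O-(tert-butyldimethylsilyl) ether of target 29 | CC(C)(C)[Si](C)(C)O[C@H](CCc1ccccc1)C[C@@H](O[Si](C)(C)C(C)(C)C)C[C@H](OC(C)=O)C/C=C/[C@@H]1CC=CC(=O)O1
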